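Read the flasks at 2.5 d, and compare them by the share of target in target plus side product.

| flask | acidic substrate | free base | electrophile | remark | time |
|---|---|---|---|---|---|
| teal | 20 mM | 14 mM | 22 mM | run made earlier |  |
| ochre | 28 mM | 14 mM | 22 mM | run made earlier |  |
| red | 44 mM | 14 mM | 22 mM | run made earlier |  |
| blue | 20 mM | 21 mM | 22 mM | run made earlier |  |
| theta | 20 mM (fed, over 12 h) | 14.0 mM | 22.0 mM | all else is in the flask from the start; the feed brings no volume worth counting | 2.5 d |
| beta | 20 mM | 14.0 mM | 22.0 mM (fed, over 12 h) | all else is in the flask from the start; the feed brings no volume worth counting | 2.5 d |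
| epsilon | 20 mM | 14.0 mM | 22.0 mM (in portions, 5, over 12 h) | first portion at the start, last at 12 h | 2.5 d |
| zeta | 20 mM | 14.0 mM | 22.0 mM | everything together at the start | 2.5 d |

| run | time / h | target / % | side product / % | acidic substrate / % |
|---|---|---|---|---|
| teal | 3.00 | 4.0 | 14.0 | 51.6 |
| teal | 6.00 | 6.3 | 22.8 | 44.6 |
| teal | 15.0 | 9.8 | 38.4 | 32.9 |
| teal | 40.0 | 14.7 | 52.3 | 19.7 |
| ochre | 6.00 | 4.5 | 27.5 | 50.0 |
| ochre | 15.0 | 6.2 | 42.6 | 38.1 |
| ochre | 30.0 | 8.4 | 52.9 | 29.6 |
| ochre | 50.0 | 10.1 | 58.9 | 24.7 |
| red | 12.0 | 2.9 | 40.8 | 50.0 |
| red | 25.0 | 5.2 | 48.4 | 45.9 |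
| red | 40.0 | 4.7 | 49.8 | 43.3 |
| red | 50.0 | 4.4 | 50.7 | 43.4 |
| blue | 4.00 | 6.9 | 17.0 | 38.1 |
| blue | 8.00 | 8.1 | 27.7 | 32.5 |
| blue | 20.0 | 13.3 | 44.0 | 20.6 |
| blue | 50.0 | 19.0 | 53.7 | 10.9 |

(scatter of a reading: 0.5 percentage points)

- percent here means acidic substrate units held: one side product counts as two
- the numbers in the tables scatter with a standard deviation of 0.5 percentage points
- steps that have been proposed: target <-> isomer of the product; acidic substrate + anion -> side product; acidic substrate + free base <-> protonated base + anion; electrophile <-> dormant form; electrophile + anion -> target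

- the flask that comes out highest in share of target in target plus side product, or "all alike" when all lie within 1.5 percentage points (theta / beta / epsilon / zeta / all alike)
- share of target in target plus side product at the end, theta
- share of target in target plus side product at the end, beta
- share of target in target plus side product at the end, epsilon
- share of target in target plus side product at the end, zeta

The proposed steps to target and to side product both draw on the anion, so it cancels from their ratio. The gain in target per gain in side product, a selectivity factor, then goes as [B]/[AH], with [B] the electrophile and [AH] the acidic substrate. Freeze [B] as an assumption for a late stretch: the readings show no electrophile, and the proposed steps take it to the dormant form as well as to target, and target on to the isomer. Take the late stretch of teal, 15.0 h to 40.0 h: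

A* = (gain in target / gain in side product) × mean [AH] = 1.85 mM

Call A* the break-even substrate: the [AH] at which target and side product, in table percent, gain equally, so the selectivity factor is A*/[AH]. As a reading, blue's stretch from 20.0 h to 50.0 h gives about the same, 1.85 mM, with more free base.

Now turn the settings by hand. Zeta is teal's recipe, whose share at 40.0 h reads 21.9%, so expect slightly more. Feed the substrate, as theta does: [AH] stays low during the feed, so expect more than zeta. Feed the electrophile, as beta does: [B], and A* with it, stays low early, and teal's side product reaches 38.4% by 15.0 h, more than it adds afterwards up to 40.0 h. So expect less than zeta. Give portions, as epsilon does: expect a value between beta and zeta, nearer beta.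

The forecast names theta, with 25.5% for theta, 17% for beta, 19% for epsilon and 22.3% for zeta, holding that “Slow substrate feed keeps substrate low while anion meets electrophile”.

The flasks give 24.8% for theta, 17.9% for beta, 18.0% for epsilon and 22.3% for zeta, so theta stands highest.

    target ⇌ isomer of the product (K = 0.490, k = 0.140 /h)
    acidic substrate + anion → side product (k = 5.80 /M/h)
    acidic substrate + free base ⇌ protonated base + anion, settled at all times (K = 0.950)
    electrophile ⇌ dormant form (K = 0.220, k = 0.0440 /h)
    electrophile + anion → target (k = 2.10 /M/h)

Theta is not at rest at 2.5 d: it holds 18.0% acidic substrate and 4.33% anion. Carry it to 25.0 d, where substrate stands at 2.98%: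

mean [AH] = 2.10 mM, A*/[AH] = 0.881, theta's own gains = 0.784

Left ten times as long, until 25.0 d, theta's share climbs to 28.3%. Beta over the same stretch:

mean [AH] = 1.62 mM, A*/[AH] = 1.14, beta's own gains = 1.09

Left ten times as long, until 25.0 d, beta's share reaches 23.1%.

The data come from a simulation with made-up constants, noise included.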